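**Retrosynthetic overview**
1. 21 ⇐ 19: the ten-membered ring is made last, by vitamin-D-type photochemical 6π ring opening of a trans-decalin 1,3-diene ester (cleaves C5–C10) followed by a thermal [1,7]-H shift (C19 → C10).
2. 19 ⇐ 17 + 18: key disconnection is the C12–O bond; a catalyst-controlled Markovnikov addition of (R)-2-methylbutanoic acid to a furyl alkene installs the whole acyloxy group and sets C12 (new method).
3. 17 ⇐ 15 + 3-bromofuran: Heck reaction on a C9 vinyl group that is carried from step 2 as the handle for the C–O step.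
4. 15 ⇐ diene 12 + methyl propiolate (Diels–Alder builds ring A and quaternary C5); 12 ⇐ ketone 6 (α-methylation, enol triflate, Suzuki vinylation).
5. 6 ⇐ 2-methylcyclohexenone by Cu-catalysed asymmetric conjugate addition (C8), aldol trapping (C9) and dehydration. Ring order: B (bought) → A → ten-membered ring.

Assumption: C5 and C10 of decalins 14–19 are erased in step 9, so these are drawn as the expected major trans-fused diastereomer (minor C5/C10 epimers are carried along); clerodane numbering (C1–C20) is used in the comments.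

**Step 1**
Reactants: 1 2-methylcyclohex-2-en-1-one; 2 methylmagnesium bromide; 3 acetaldehyde
Product: 5 (2R,3R)-2-(1-hydroxyethyl)-2,3-dimethylcyclohexan-1-one, via magnesium enolate 4 (not isolated)
Conditions: Cu(OTf)2 (3 mol%), chiral imidazolinium NHC precursor (4 mol%), Et2O, −30 °C; then 3, −78 °C; aq NH4Cl
Reagents that add atoms: methylmagnesium bromide C[Mg]Br; acetaldehyde CC=O
Why: Cu/chiral-NHC asymmetric conjugate addition (tandem conjugate addition–aldol) sets C8 (3R) under catalyst control, and enolate 4 attacks acetaldehyde anti to the new C3 methyl, fixing quaternary C9 with the two methyls cis.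

**Step 2**
Reactants: 5 (2R,3R)-2-(1-hydroxyethyl)-2,3-dimethylcyclohexan-1-one
Product: 6 (2S,3R)-2-ethenyl-2,3-dimethylcyclohexan-1-one
Conditions: Burgess reagent (1.5 equiv), PhMe, 70 °C
Reagents that add atoms: none
Why: Burgess dehydration (syn Ei elimination of the sulfamate) can only take a methyl hydrogen because the other β-carbon is quaternary, so the terminal vinyl group forms and the stereocentres are untouched.

**Step 3**
Reactants: 6 (2S,3R)-2-ethenyl-2,3-dimethylcyclohexan-1-one; 7 iodomethane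
Product: 8 (2S,3R,6RS)-2-ethenyl-2,3,6-trimethylcyclohexan-1-one
Conditions: LDA, THF, −78 °C; MeI, −78 → 0 °C
Reagents that add atoms: iodomethane CI
Why: Enolate alkylation at the only enolisable α-carbon (future C5); its configuration is irrelevant because it becomes sp2 in step 4.

**Step 4**
Reactants: 8 (2S,3R,6RS)-2-ethenyl-2,3,6-trimethylcyclohexan-1-one; 9 N-phenylbis(trifluoromethanesulfonimide)
Product: 10 (5R,6S)-6-ethenyl-2,5,6-trimethylcyclohex-1-en-1-yl trifluoromethanesulfonate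
Conditions: KHMDS, THF, −78 → 0 °C; PhNTf2
Reagents that add atoms: N-phenylbis(trifluoromethanesulfonimide) O=S(=O)(N(c1ccccc1)S(=O)(=O)C(F)(F)F)C(F)(F)F
Why: Enolate O-triflation (enol triflate formation); only one enolate regioisomer is possible, giving the tetrasubstituted C5=C10 enol triflate.

**Step 5**
Reactants: 10 (5R,6S)-6-ethenyl-2,5,6-trimethylcyclohex-1-en-1-yl trifluoromethanesulfonate; 11 4,4,5,5-tetramethyl-2-vinyl-1,3,2-dioxaborolane
Product: 12 (3S,4R)-2,3-diethenyl-1,3,4-trimethylcyclohex-1-ene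
Conditions: Pd(dppf)Cl2 (5 mol%), K3PO4, dioxane/H2O, 80 °C
Reagents that add atoms: 4,4,5,5-tetramethyl-2-vinyl-1,3,2-dioxaborolane C=CB1OC(C)(C)C(C)(C)O1
Why: Suzuki–Miyaura coupling of the enol triflate installs the C1=C2 vinyl group and gives the 1-vinylcyclohexene diene without touching a stereocentre.

**Step 6**
Reactants: 12 (3S,4R)-2,3-diethenyl-1,3,4-trimethylcyclohex-1-ene; 13 methyl propiolate
Product: 15 methyl (4aR,5S,6R,8aR)-5-ethenyl-5,6,8a-trimethyl-4a,5,6,7,8,8a-hexahydronaphthalene-1-carboxylate, via skipped-diene cycloadduct 14 (not isolated)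
Conditions: 13 (5 equiv), BHT, PhMe, 130 °C (sealed tube); then DBU (0.3 equiv), 80 °C
Reagents that add atoms: methyl propiolate C#CC(=O)OC
Why: Diels–Alder reaction with "ortho" regiochemistry (the unhindered diene CH2 bonds to the ynoate β-carbon, as for 2,6,6-trimethyl-1-vinylcyclohexene) builds ring A and quaternary C5 anti to the pseudo-axial C9 methyl, and DBU-mediated prototropic isomerisation of 14 gives the conjugated 1,3-diene ester with C10 protonated on the face away from both angular methyls (trans fusion).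

**Step 7**
Reactants: 15 methyl (4aR,5S,6R,8aR)-5-ethenyl-5,6,8a-trimethyl-4a,5,6,7,8,8a-hexahydronaphthalene-1-carboxylate; 16 3-bromofuran
Product: 17 methyl (4aR,5R,6R,8aR)-5-[(E)-2-(furan-3-yl)ethenyl]-5,6,8a-trimethyl-4a,5,6,7,8,8a-hexahydronaphthalene-1-carboxylate
Conditions: Pd2(dba)3 (2.5 mol%), [HP(t-Bu)3]BF4 (10 mol%), Cy2NMe, dioxane, 80 °C
Reagents that add atoms: 3-bromofuran Brc1ccoc1
Why: Mizoroki–Heck reaction at the only terminal alkene; quaternary C9 offers no β′-hydrogen, so only the (E)-furyl alkene forms, and the internal electron-poor ring dienoate inserts far more slowly.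

**Step 8**
Reactants: 17 methyl (4aR,5R,6R,8aR)-5-[(E)-2-(furan-3-yl)ethenyl]-5,6,8a-trimethyl-4a,5,6,7,8,8a-hexahydronaphthalene-1-carboxylate; 18 (R)-2-methylbutanoic acid
Product: 19 methyl (4aR,5S,6R,8aR)-5-[(2R)-2-(furan-3-yl)-2-{[(2R)-2-methylbutanoyl]oxy}ethyl]-5,6,8a-trimethyl-4a,5,6,7,8,8a-hexahydronaphthalene-1-carboxylate
Conditions: 18 (5 equiv), chiral confined imidodiphosphorimidate (IDPi) Brønsted acid (5 mol%), PhMe/methylcyclohexane, −40 °C; Et3N quench
Reagents that add atoms: (R)-2-methylbutanoic acid CC[C@@H](C)C(=O)O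
Why: Proposed new method: the confined chiral acid protonates the electron-rich furyl alkene at C11 (Markovnikov) to give a 3-furylcarbinyl cation (vinylogous oxocarbenium) held as a contact ion pair in the chiral anion pocket, and the carboxylic acid attacks one face of C12 to form the C12–O bond as the 12R ester under catalyst control (the catalyst enantiomer is chosen by screening, the remote C8/C9 centres exert no control, and the electron-poor dienoate is not protonated); the closest known reaction types are IDPi-catalysed asymmetric hydroalkoxylation/hydroarylation of styrenes and racemic strong-acid-catalysed Markovnikov addition of carboxylic acids to vinylarenes, whereas an intermolecular catalyst-controlled hydroacyloxylation of a heteroaryl alkene is not known.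

**Step 9**
Reactants: 19 methyl (4aR,5S,6R,8aR)-5-[(2R)-2-(furan-3-yl)-2-{[(2R)-2-methylbutanoyl]oxy}ethyl]-5,6,8a-trimethyl-4a,5,6,7,8,8a-hexahydronaphthalene-1-carboxylate
Product: 21 methyl (1E,3Z,6S,7R)-6-[(2R)-2-(furan-3-yl)-2-{[(2R)-2-methylbutanoyl]oxy}ethyl]-6,7-dimethyl-10-methylidenecyclodeca-1,3-diene-1-carboxylate, via seco-triene 20 (not isolated)
Conditions: hν (300 nm), degassed MTBE, 0 °C; then dark, 60 °C, 12 h (recovered 19 recycled)
Reagents that add atoms: none
Why: Photochemical conrotatory 6π electrocyclic ring opening of the trans-fused cyclohexadiene cleaves C5–C10 to seco-triene 20 with the C19 methyl turned inward, and a thermal antarafacial [1,7]-sigmatropic hydrogen shift from C19 to C10 (the provitamin D → previtamin D → vitamin D sequence) gives the exocyclic methylene and the cis,cis-diene while C8, C9, C12 and the acyl centre are untouched.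

**Compound list**
1 | 2-methylcyclohex-2-en-1-one | CC1=CCCCC1=O | starting material
2 | methylmagnesium bromide | C[Mg]Br | starting material
3 | acetaldehyde | CC=O | starting material
4 | bromo{[(3R)-2,3-dimethylcyclohex-1-en-1-yl]oxy}magnesium (magnesium enolate) | C1CC[C@@H](C)C(C)=C1O[Mg]Br | intermediate
5 | (2R,3R)-2-(1-hydroxyethyl)-2,3-dimethylcyclohexan-1-one (carbinol epimers) | C1CC[C@@H](C)[C@](C)(C(C)O)C1=O | intermediate
6 | (2S,3R)-2-ethenyl-2,3-dimethylcyclohexan-1-one | C1CC[C@@H](C)[C@](C)(C=C)C1=O | intermediate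
7 | iodomethane | CI | starting material
8 | (2S,3R,6RS)-2-ethenyl-2,3,6-trimethylcyclohexan-1-one (C6 epimers) | CC1CC[C@@H](C)[C@](C)(C=C)C1=O | intermediate
9 | N-phenylbis(trifluoromethanesulfonimide) | O=S(=O)(N(c1ccccc1)S(=O)(=O)C(F)(F)F)C(F)(F)F | starting material
10 | (5R,6S)-6-ethenyl-2,5,6-trimethylcyclohex-1-en-1-yl trifluoromethanesulfonate | CC=1CC[C@@H](C)[C@](C)(C=C)C=1OS(=O)(=O)C(F)(F)F | intermediate
11 | 4,4,5,5-tetramethyl-2-vinyl-1,3,2-dioxaborolane | C=CB1OC(C)(C)C(C)(C)O1 | starting material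
12 | (3S,4R)-2,3-diethenyl-1,3,4-trimethylcyclohex-1-ene | CC=1CC[C@@H](C)[C@](C)(C=C)C=1C=C | intermediate
13 | methyl propiolate | C#CC(=O)OC | starting material
14 | methyl (5S,6R,8aR)-5-ethenyl-5,6,8a-trimethyl-3,5,6,7,8,8a-hexahydronaphthalene-1-carboxylate (skipped 1(10),3-diene) | C[C@@]12CC[C@@H](C)[C@](C)(C=C)C1=CCC=C2C(=O)OC | intermediate
15 | methyl (4aR,5S,6R,8aR)-5-ethenyl-5,6,8a-trimethyl-4a,5,6,7,8,8a-hexahydronaphthalene-1-carboxylate | C[C@@]12CC[C@@H](C)[C@](C)(C=C)[C@H]1C=CC=C2C(=O)OC | intermediate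
16 | 3-bromofuran | Brc1ccoc1 | starting material
17 | methyl (4aR,5R,6R,8aR)-5-[(E)-2-(furan-3-yl)ethenyl]-5,6,8a-trimethyl-4a,5,6,7,8,8a-hexahydronaphthalene-1-carboxylate | C[C@@]12CC[C@@H](C)[C@](C)(/C=C/c3ccoc3)[C@H]1C=CC=C2C(=O)OC | intermediate
18 | (R)-2-methylbutanoic acid | CC[C@@H](C)C(=O)O | starting material
19 | methyl (4aR,5S,6R,8aR)-5-[(2R)-2-(furan-3-yl)-2-{[(2R)-2-methylbutanoyl]oxy}ethyl]-5,6,8a-trimethyl-4a,5,6,7,8,8a-hexahydronaphthalene-1-carboxylate | C[C@@]12CC[C@@H](C)[C@](C)(C[C@@H](OC(=O)[C@H](C)CC)c3ccoc3)[C@H]1C=CC=C2C(=O)OC | intermediate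
20 | methyl (1Z,2Z,4E,6S,7R)-6-[(2R)-2-(furan-3-yl)-2-{[(2R)-2-methylbutanoyl]oxy}ethyl]-6,7,10-trimethylcyclodeca-1(10),2,4-triene-1-carboxylate (5,10-seco-triene) | C/C1=C(C(=O)OC)\C=C/C=C/[C@@](C)(C[C@@H](OC(=O)[C@H](C)CC)c2ccoc2)[C@H](C)CC1 | intermediate
21 | methyl (1E,3Z,6S,7R)-6-[(2R)-2-(furan-3-yl)-2-{[(2R)-2-methylbutanoyl]oxy}ethyl]-6,7-dimethyl-10-methylidenecyclodeca-1,3-diene-1-carboxylate (CNP0305973.1) | C=C1CC[C@@H](C)[C@](C)(C[C@@H](OC(=O)[C@H](C)CC)c2ccoc2)C/C=C\C=C/1C(=O)OC | target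

**Step count and risks**
Total steps: 9. Longest linear sequence: 9 (from 1).

Steps most likely to fail:

Step 8 (new C–O bond formation). Risks are poor face selectivity at C12, loss of a proton from the furyl cation back to 17, furan oligomerisation and acid-mediated epimerisation of the product. The fallback uses known chemistry only, sets out from 15 and returns at 19. Hydroboration–oxidation of the vinyl group of 15 (9-BBN, then NaBO3) gives methyl (4aR,5S,6R,8aR)-5-(2-hydroxyethyl)-5,6,8a-trimethyl-4a,5,6,7,8,8a-hexahydronaphthalene-1-carboxylate F1. Dess–Martin oxidation gives the corresponding 5-(2-oxoethyl) aldehyde F2. Addition of 3-furyllithium (from 16 and n-BuLi, −78 °C) gives the 5-[2-(furan-3-yl)-2-hydroxyethyl] carbinol F3 as a C12 epimer mixture. MnO2 oxidation gives the 5-[2-(furan-3-yl)-2-oxoethyl] ketone F4. Noyori asymmetric transfer hydrogenation (or CBS reduction), with the catalyst enantiomer chosen for 12R, gives the (2R)-2-(furan-3-yl)-2-hydroxyethyl alcohol F5. Esterification of F5 with 18 (EDC, catalytic DMAP, 0 °C) gives 19.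

Step 9 (photochemical ring expansion). Risks are thermal re-closure of 20 to a cis-fused diene in competition with the [1,7]-H shift, over-irradiation of 21, and photoreactions of the furan or furylic ester. The fallback sets out from 15 and returns at 21; it moves the ring expansion ahead of side-chain installation so that the only chromophore is the dienoate and the material is cheap and recyclable. Irradiation of 15 (300 nm, 0 °C) gives methyl (1Z,2Z,4E,6S,7R)-6-ethenyl-6,7,10-trimethylcyclodeca-1(10),2,4-triene-1-carboxylate F6, which on warming to 60 °C gives methyl (1E,3Z,6S,7R)-6-ethenyl-6,7-dimethyl-10-methylidenecyclodeca-1,3-diene-1-carboxylate F7. A room-temperature oxidative Heck reaction of F7 with furan-3-ylboronic acid (Pd(OAc)2, O2) gives methyl (1E,3Z,6R,7R)-6-[(E)-2-(furan-3-yl)ethenyl]-6,7-dimethyl-10-methylidenecyclodeca-1,3-diene-1-carboxylate F8. Markovnikov addition of 18 to F8 under the step 8 conditions then gives 21.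

Step 6 (Diels–Alder at a tetrasubstituted diene terminus). Risks are low reactivity of the hindered diene and the wrong regiochemistry. The fallback sets out from 10 and returns at 15; it replaces the cycloaddition by a 6π electrocyclisation. Sonogashira coupling of 10 with methyl (E)-pent-2-en-4-ynoate (Pd(PPh3)2Cl2, CuI, Et3N) gives methyl (2E)-5-[(5R,6S)-6-ethenyl-2,5,6-trimethylcyclohex-1-en-1-yl]pent-2-en-4-ynoate F9. Lindlar semihydrogenation gives methyl (2E,4Z)-5-[(5R,6S)-6-ethenyl-2,5,6-trimethylcyclohex-1-en-1-yl]penta-2,4-dienoate F10. Heating F10 (PhMe, 140 °C) causes disrotatory 6π ring closure to methyl (5S,6R,8aS)-5-ethenyl-5,6,8a-trimethyl-1,5,6,7,8,8a-hexahydronaphthalene-1-carboxylate F11, and a [1,5]-H shift (or DBU) moves the diene into conjugation to give 15.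

**Further compounds**
F1 | step 8 | methyl (4aR,5S,6R,8aR)-5-(2-hydroxyethyl)-5,6,8a-trimethyl-4a,5,6,7,8,8a-hexahydronaphthalene-1-carboxylate | C[C@@]12CC[C@@H](C)[C@](C)(CCO)[C@H]1C=CC=C2C(=O)OC
F2 | step 8 | methyl (4aR,5S,6R,8aR)-5,6,8a-trimethyl-5-(2-oxoethyl)-4a,5,6,7,8,8a-hexahydronaphthalene-1-carboxylate | C[C@@]12CC[C@@H](C)[C@](C)(CC=O)[C@H]1C=CC=C2C(=O)OC
F3 | step 8 | methyl (4aR,5S,6R,8aR)-5-[2-(furan-3-yl)-2-hydroxyethyl]-5,6,8a-trimethyl-4a,5,6,7,8,8a-hexahydronaphthalene-1-carboxylate (C12 epimers) | C[C@@]12CC[C@@H](C)[C@](C)(CC(O)c3ccoc3)[C@H]1C=CC=C2C(=O)OC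
F4 | step 8 | methyl (4aR,5S,6R,8aR)-5-[2-(furan-3-yl)-2-oxoethyl]-5,6,8a-trimethyl-4a,5,6,7,8,8a-hexahydronaphthalene-1-carboxylate | C[C@@]12CC[C@@H](C)[C@](C)(CC(=O)c3ccoc3)[C@H]1C=CC=C2C(=O)OC
F5 | step 8 | methyl (4aR,5S,6R,8aR)-5-[(2R)-2-(furan-3-yl)-2-hydroxyethyl]-5,6,8a-trimethyl-4a,5,6,7,8,8a-hexahydronaphthalene-1-carboxylate | C[C@@]12CC[C@@H](C)[C@](C)(C[C@@H](O)c3ccoc3)[C@H]1C=CC=C2C(=O)OC
F6 | step 9 | methyl (1Z,2Z,4E,6S,7R)-6-ethenyl-6,7,10-trimethylcyclodeca-1(10),2,4-triene-1-carboxylate | C/C1=C(C(=O)OC)\C=C/C=C/[C@@](C)(C=C)[C@H](C)CC1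
F7 | step 9 | methyl (1E,3Z,6S,7R)-6-ethenyl-6,7-dimethyl-10-methylidenecyclodeca-1,3-diene-1-carboxylate | C=C1CC[C@@H](C)[C@](C)(C=C)C/C=C\C=C/1C(=O)OC
F8 | step 9 | methyl (1E,3Z,6R,7R)-6-[(E)-2-(furan-3-yl)ethenyl]-6,7-dimethyl-10-methylidenecyclodeca-1,3-diene-1-carboxylate | C=C1CC[C@@H](C)[C@](C)(/C=C/c2ccoc2)C/C=C\C=C/1C(=O)OC
F9 | step 6 | methyl (2E)-5-[(5R,6S)-6-ethenyl-2,5,6-trimethylcyclohex-1-en-1-yl]pent-2-en-4-ynoate | CC=1CC[C@@H](C)[C@](C)(C=C)C=1C#C/C=C/C(=O)OC
F10 | step 6 | methyl (2E,4Z)-5-[(5R,6S)-6-ethenyl-2,5,6-trimethylcyclohex-1-en-1-yl]penta-2,4-dienoate | CC=1CC[C@@H](C)[C@](C)(C=C)C=1/C=C\C=C\C(=O)OC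
F11 | step 6 | methyl (5S,6R,8aS)-5-ethenyl-5,6,8a-trimethyl-1,5,6,7,8,8a-hexahydronaphthalene-1-carboxylate (C1 epimers) | C[C@@]12CC[C@@H](C)[C@](C)(C=C)C1=CC=CC2C(=O)OC
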